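(All runs are simulated on assumed constants; scatter was added.)

I counted in one unit, molecules of target per molecule of catalyst charged (the turnover number), because the catalyst is the smaller charge, 10 µM against 0.0500 mM of capture agent.

| setting | summer | noon | winter | dawn | oak | maple | larch |
|---|---|---|---|---|---|---|---|
| starting material | 0.50 mM | 0.50 mM | 0.50 mM | 0.50 mM | 0.50 mM (fed, over 50 s) | 0.50 mM | 0.50 mM |
| second substrate | 1 mM | 1 mM | 1 mM | 1 mM | 1.00 mM | 1.00 mM | 1.00 mM (fed, over 50 s) |
| capture agent | 0.050 mM | 0.050 mM | 0.050 mM | 0.10 mM | 0.0500 mM | 0.0500 mM | 0.0500 mM |
| free catalyst | 10 µM | 5 µM | 7.5 µM | 10 µM | 10 µM | 10 µM | 10 µM |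
| remark | run made earlier | run made earlier | run made earlier | run made earlier | all else is in the flask from the start; the feed brings no volume worth counting | everything together at the start | all else is in the flask from the start; the feed brings no volume worth counting |
| time |  |  |  |  | 4.0 min | 4.0 min | 4.0 min |

- summer (time / min: target / %, starting material / %): 0.500: 32.0, 29.1; 1.33: 35.6, 13.6; 2.50: 38.4, 10.7; 4.00: 37.2, 8.3
- noon (time / min: target / %, starting material / %): 0.417: 15.8, 39.9; 0.833: 19.1, 24.5; 2.00: 19.3, 11.9; 5.00: 18.7, 5.1
- winter (time / min: target / %, starting material / %): 1.33: 27.6, 17.3; 2.50: 29.6, 11.4; 4.00: 28.0, 7.9; 5.00: 28.6, 5.8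
- dawn (time / min: target / %, starting material / %): 0.667: 23.3, 29.2; 1.50: 23.9, 17.0; 3.00: 23.9, 11.2; 5.00: 23.8, 8.0

(standard deviation of a reading: 1 percentage point)

- in percentages every species weighs as the starting material in it: one self-condensation product counts as two
- what may be going on: starting material + free catalyst <-> catalyst intermediate A; catalyst intermediate A -> free catalyst + target; second substrate + free catalyst <-> catalyst intermediate B; catalyst intermediate B -> free catalyst + second product; catalyst intermediate B + capture agent -> trapped intermediate; 2 starting material -> self-condensation product

* the best flask by amount of target, in percent of the starting material charged; "all alike" if 1.5 percentage points covers them all (oak / maple / larch / all alike)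
* amount of target at the end, in percent of the starting material charged, oak
* amount of target at the end, in percent of the starting material charged, maple
* amount of target at the end, in percent of the starting material charged, larch

The catalyst's balance has one exit: capture agent meets catalyst intermediate B and forms trapped intermediate. The first setting is the catalyst charge. By hand, a fixed turnover number makes the target plateau follow the charge, and it did: the plateaus read 19.0 at noon, 19.0 in winter and 18.5 in summer.

The second setting is capture agent. Target forms in proportion to [starting material][free catalyst], and trapping in proportion to [second substrate][capture agent][free catalyst], so free catalyst cancels. Target per catalyst trapped is then s[starting material]/([second substrate][capture agent]). Taking summer's mean [starting material] over its first reading, 0.323 mM, I read the constant s, the trapping ratio, as 2.87 mM. By hand, doubling capture agent halves the turnover number to 9.25, but dawn read 11.9. Read through s, that reading puts dawn's mean [starting material] at 0.413 mM, richer than summer's.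

The third setting is the feed. Maple repeats summer, so I expected 37.1%. Oak's ramp over that same first stretch averages 0.150 mM of starting material, counting what was fed and none used, and by s I estimated 17.2% of target from it. Larch's ramp averages 0.300 mM of second substrate, counted the same way, and with summer's mean [starting material] s gives an estimated turnover number of 61.8, above the 50.0 the charge allows. So I ranked larch first, without a figure.

The forecast also chose larch, with oak at 15%, a little under mine, maple at 37.5% and larch at 58%, saying of oak “feeding starting material keeps it low while catalyst dies at the same rate”.

The flasks gave oak 22.1%, maple 36.9% and larch 65.7%.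

    starting material + free catalyst ⇌ catalyst intermediate A (K = 710 M⁻¹, k = 9000 M⁻¹ s⁻¹)
    catalyst intermediate A → free catalyst + target (k = 61.0 s⁻¹)
    second substrate + free catalyst ⇌ catalyst intermediate B (K = 1700 M⁻¹, k = 11000 M⁻¹ s⁻¹)
    catalyst intermediate B → free catalyst + second product (k = 1.40 s⁻¹)
    catalyst intermediate B + capture agent → trapped intermediate (k = 1600 M⁻¹ s⁻¹)
    2 starting material → self-condensation product (k = 46.0 M⁻¹ s⁻¹)

In oak, of the turnover up to 4.00 min, half of the second product had formed by 0.296 min and half of the self-condensation product by 0.902 min, and at 0.833 min trapped intermediate held 85.5% of the catalyst. Read through s, oak's target means its catalyst met a mean of 0.192 mM of starting material. Taking that same mean, and second substrate and capture agent as charged, s gives 55.1% of target for oak's neighbour with 0.020 mM of capture agent, and after 4.00 min that flask stands at 56.2%.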